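# Lasiodiplactone A (22) by benzannulation of a twelve-membered ynolide

## Analysis of the target

Lasiodiplactone A (22) is a tetracycle built around one pentasubstituted benzene ring. Going round the arene, it carries a methoxy group, one hydrogen, a ketal oxygen, a benzylic CH2, a heptamethylene chain and an ester carbonyl. The ester and the chain close a 12-membered lactone whose only stereocentre is the (R)-methylcarbinol. The ketal oxygen and the benzylic CH2 belong to a pyran ring that is cis-fused to a tetrahydrofuran, giving a mixed aryl alkyl ketal with three contiguous stereocentres: the methyl-bearing ketal carbon (S), the ring-fusion CH (S) and the CH–CH3 carbon (S). The ketal methyl, the ring-fusion hydrogen and the C-methyl lie on one face of the tetrahydrofuran. The two stereochemical domains are separated by the arene and cannot control each other. The ketal is acid-labile, and the benzoate is flanked by two ortho substituents, so it is hard to make by esterification once the arene is complete. The strategy rests on three observations: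
- The ester-bearing arene carbon and its chain-bearing neighbour are the two sp carbons of a 2-ynoate that is already part of the lactone.
- The other four arene carbons (C–OMe, C–H, C–O, C–CH2) show the 1,3-dioxygen pattern of a silylated β-keto ester dienolate with a one-carbon substituent at its terminus.
- The benzylic CH2 next to a phenol oxygen is the mark of an o-quinone methide.

## Retrosynthetic reasoning

**22 ⇒ 21.** The O–CH3 bond on the aryl oxygen next to the lactone carbonyl is cut last. In 21 this is the only free hydroxyl, because the other aryl oxygen is locked in the ketal. The methylation therefore needs no differentiation of two phenols, and the hydrogen-bonded hydroxyl can simply be forced.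

**21 ⇒ 16 + 19.** Two bonds of the pyran ring are cut together: the benzylic CH2–CH bond and the aryl O–C(ketal) bond. This is the retron of an inverse-demand hetero-Diels–Alder reaction between o-quinone methide 20 and enol ether 19. Intermediate 20 is not stored; it arises from 16 by 1,4-elimination of the benzylic methoxy group. This cut, rather than one in the tetrahydrofuran, makes the pyran ring, the ketal carbon and the ring-fusion stereocentre in one step and lets the single stereocentre of 19 control both. The forward reaction must generate 20 in the presence of an acid-sensitive enol ether and add it to the face of 19 away from its methyl group.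

**19 ⇒ 18 ⇒ 17.** The enol ether double bond goes back to lactol 18 by dehydration, and the methyl on the future ketal carbon to addition of a methyl nucleophile to lactone 17. The C-methyl stereocentre is bought with 17 and sits β to the carbonyl, where it cannot epimerise.

**16 ⇒ 9 + 13 (key disconnection).** The two arene bonds flanking the ester-bearing and chain-bearing carbons are cut (C14a–C14 and C10a–C11 of 16). One side is the intact 12-membered lactone with a triple bond, 9. The other is a four-carbon unit oxygenated at C1 and C3 and carrying CH2OMe at C4, diene 13. Cutting here and not in the macrocycle means the di-ortho-substituted benzoate is never formed from a hindered acid; it exists as an ordinary ynoate ester before the arene does. The same cut delivers the benzylic carbon in the right place, so no electrophilic substitution on a resorcylate is needed. The forward reaction must combine the two partners with polarity-controlled regiochemistry (14), aromatise (15) and lose the silyl groups.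

**13 ⇒ 11 ⇒ 10.** The diene is the product of two successive enol silylations of keto ester 10, the second through the extended dienolate 12.

**9 ⇒ 7.** The acyl C–O bond of the lactone is cut. The acid of 7 is linear and unhindered, so it is activated as mixed anhydride 8 and closed at high dilution; the carbinol C–O bond is not touched.

**7 ⇒ 5.** The bond between the alkyne carbon and the carboxyl carbon is cut; the forward step is carboxylation of dianion 6.

**5 ⇒ 4 ⇒ 1 + 2.** The terminal alkyne of 5 is first traced back to the internal alkyne of 4 (isomerisation along the chain). Then the CH2–C(sp) bond next to the carbinol is cut, giving acetylide 3 (from 1) and epoxide 2. The (R)-centre is bought with 2, and the eleven-carbon chain is assembled in two steps.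

## Alternatives that were turned down

**Alternative 1:** Ramberg–Bäcklund contraction of a thia-lactone.
- Disconnection: the macrocycle is opened between the benzylic carbon of the chain and its neighbour, and a sulfur atom is inserted, giving the 13-membered benzylic sulfone A1.
- Forward key step: Ramberg–Bäcklund reaction of A1 under basic halogenating conditions (hydroxide, a perhalomethane). α-Halogenation, episulfone formation and loss of SO2 join the two sulfur-bound carbons and give the styrenyl lactone A2 as an E/Z mixture, which is then hydrogenated to 22.
- For: ring closure by thiolate alkylation is among the most dependable macrocyclisations. On that point it is stronger than the lactonisation leading to 9.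
- Against: the contraction exposes a lactone and an electron-rich arene to hydroxide and to carbene formed from the halogen donor. It does nothing for the real difficulties, since the pentasubstituted arene must still be made and carry two different benzylic handles, and the hindered ester must still be formed from a 2,6-disubstituted benzoic acid. One C–C bond costs four operations (thioether closure, oxidation, contraction, hydrogenation).
- Comparison: the chosen route concedes the easier ring closure but forms the arene, places all five substituents and needs no later reduction.

**Alternative 2:** Desymmetrising C–H lactonisation of an isopropyl group.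
- Disconnection: the O–CH2 bond of the tetrahydrofuran, formed at the lactone stage from the isopropyl acid A3.
- Forward key step: a chiral Mn(OTf)2–bis(pyridylmethyl)bipyrrolidine catalyst with aqueous peroxide oxidises one of the two diastereotopic methyl groups of A3 under carboxylate direction and closes the trans-lactone A4. Methyl addition, pivalate removal and ketalisation would follow.
- For: the C-methyl stereocentre is created from an achiral isopropyl group by catalyst control, without a chiral-pool lactone. On that point it is stronger than buying 17.
- Against: A3 is the most advanced intermediate of that route and holds C–H bonds weaker than a methyl C–H (two benzylic CH2 groups, the tertiary isopropyl C–H, the lactone carbinol C–H) and an oxidisable arene. The catalyst must also choose between two methyl groups next to an α-stereocentre that needs its own asymmetric step. At least three steps remain after the oxidation.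
- Comparison: the chosen route sets the ring-fusion CH and the ketal carbon in one cycloaddition from one purchased stereocentre, and its risk sits in an early convergent step rather than a late oxidation.

**Alternative 3:** Acylketene macrolactonisation, then transannular aldol aromatisation.
- Disconnection: the lactone acyl C–O bond and the arene bond between the ester-bearing and chain-bearing carbons, both traced to the diketo-dioxinone A5.
- Forward key step: heating A5 at high dilution releases an acylketene that is captured by the secondary alcohol (16-membered ring). Carbonate base and then acid bring about the transannular aldol condensation and aromatisation to de-O-methyllasiodiplodin A6.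
- For: like the chosen route, it makes the hindered ester before the arene exists. Ketene capture in a 16-membered ring is more reliable than closing a 12-membered ynolide, and the aromatisation has no regiochemical question. On both counts it is as strong or stronger.
- Against: A6 has hydrogen where the benzylic carbon of the pyran ring must stand. That carbon would have to be added by electrophilic substitution on a resorcylate, where the position between the two hydroxyls competes. A5 also takes several steps of sensitive polycarbonyl chemistry.
- Comparison: the chosen route brings the CH2OMe handle in regiospecifically during the arene-forming step and reaches both components in four and two steps.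

Key step: step 7

Remark on the chemistry: 11, 12 and 13 are drawn as single geometric isomers, 14 without configuration at its two sp3 ring carbons and 18 as an anomeric mixture; none of these elements survives into 16 or 19. Lactone 17 is taken as commercially available in enantiopure form.

## Route

Step 1
Reactants: 1 oct-1-yne; 2 (R)-propylene oxide [(2R)-2-methyloxirane]
Product: 4 (R)-undec-4-yn-2-ol, via lithium oct-1-yn-1-ide 3 (not isolated)
Conditions: n-BuLi, THF, −78 °C; BF3·OEt2; then 2, −78 °C; aqueous work-up
Reagents that add atoms: none
Why: BF3-promoted SN2 opening of a terminal epoxide by a lithium acetylide at the unsubstituted carbon. The stereocentre of 2 is not involved and is carried over as (R).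

Step 2
Reactants: 4 (R)-undec-4-yn-2-ol
Product: 5 (R)-undec-10-yn-2-ol
Conditions: KH, H2N(CH2)3NH2, 0 °C → rt; then H2O
Reagents that add atoms: none
Why: Alkyne zipper isomerisation: the potassium amide moves the triple bond through propargyl/allenyl anions along the chain until it is trapped irreversibly as the terminal acetylide at the end remote from the alkoxide. The carbinol C–H is not acidic under these conditions, so the (R)-centre should be kept.

Step 3
Reactants: 5 (R)-undec-10-yn-2-ol
Product: 7 (R)-11-hydroxydodec-2-ynoic acid, via dilithium alkoxide acetylide 6 (not isolated)
Conditions: n-BuLi (2.2 equiv), THF, −78 → 0 °C; CO2, −78 °C → rt; 1 M HCl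
Reagents that add atoms: carbon dioxide, O=C=O
Why: Carboxylation of a lithium acetylide. The alkoxide needs no protecting group, since any carbonate formed there reverts to the alcohol on acidification.

Step 4
Reactants: 7 (R)-11-hydroxydodec-2-ynoic acid
Product: 9 (12R)-12-methyl-1-oxacyclododec-3-yn-2-one, via mixed 2,4,6-trichlorobenzoic anhydride 8 (not isolated)
Conditions: 2,4,6-Cl3C6H2COCl, Et3N, THF, rt; then slow addition to 4-(dimethylamino)pyridine, toluene, 80 °C, high dilution
Reagents that add atoms: none
Why: Yamaguchi macrolactonisation. Activation is at the acyl carbon, so the carbinol keeps its (R) configuration; a 12-membered ring tolerates the linear C–C≡C–C unit much as cyclododecyne does, and high dilution holds back diolide formation.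

Step 5
Reactants: 10 methyl 5-methoxy-3-oxopentanoate
Product: 11 methyl (2Z)-5-methoxy-3-(trimethylsilyloxy)pent-2-enoate
Conditions: TMSCl, Et3N, toluene, rt
Reagents that add atoms: chlorotrimethylsilane, C[Si](C)(C)Cl
Why: O-Silylation of the enolised β-keto ester under mild amine conditions, the standard first stage towards 1,3-bis(silyloxy)dienes. The base is too weak to trigger loss of the β-methoxy group.

Step 6
Reactants: 11 methyl (2Z)-5-methoxy-3-(trimethylsilyloxy)pent-2-enoate
Product: 13 (1Z,3Z)-1,5-dimethoxy-1,3-bis(trimethylsilyloxy)penta-1,3-diene, via lithium dienolate 12 (not isolated)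
Conditions: TMSCl, then LiN(i-Pr)2, THF, −78 °C → rt; hexane, filtration; used crude
Reagents that add atoms: chlorotrimethylsilane, C[Si](C)(C)Cl
Why: γ-Deprotonation of the silyloxy enoate gives the extended dienolate, which is silylated on the ester oxygen to the ketene acetal. With the silyl chloride present from the start, the dienolate should be trapped before it can expel methoxide from C5.

Step 7
Reactants: 9 (12R)-12-methyl-1-oxacyclododec-3-yn-2-one; 13 (1Z,3Z)-1,5-dimethoxy-1,3-bis(trimethylsilyloxy)penta-1,3-diene
Product: 16 (3R)-12,14-dihydroxy-11-(methoxymethyl)-3-methyl-3,4,5,6,7,8,9,10-octahydro-1H-2-benzoxacyclododecin-1-one, via cyclohexa-1,4-diene cycloadduct 14 (not isolated), via bis(trimethylsilyl) aryl ether 15 (not isolated)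
Conditions: 13 (3–4 equiv, in portions), neat or minimal o-xylene, 130–140 °C, sealed tube, Ar; then MeOH, cat. HCl, 0 °C → rt
Reagents that add atoms: none
Why: A thermal normal-demand [4+2] cycloaddition between the s-cis diene 13 and the ynoate 9 gives cyclohexa-1,4-diene 14, probably asynchronously with the bond from diene C4 to the ynoate β-carbon leading. In 14 the carbon next to the ester carries OMe and OSiMe3 and the carbon across the ring carries a doubly allylic hydrogen, so 1,4-elimination of methanol aromatises it to 15, and acidic methanol removes both silyl groups to give 16. The closest known reaction type is the Diels–Alder/aromatisation of 1-alkoxy-1,3-bis(silyloxy)dienes with 2-alkynoates, macrocyclic ynolides included, to give resorcylates. The only ring formed is the benzene ring, closed intermolecularly by the two new σ bonds of a suprafacial cycloaddition onto the existing 12-membered lactone, which stays intact. No stereocentre is created that survives: the two sp3 centres of 14 are erased on aromatisation and the remote (R)-carbinol is untouched. The step needs regioselectivity, which the substrates secure by matched polarity: both oxygen donors (C1 and C3) push the largest HOMO coefficient of 13 to C4, and the ester puts the largest LUMO coefficient of 9 on its β-carbon, so CH2OMe ends next to the chain and the ketene-acetal carbon next to the ester. Work-up in methanol is chosen so that any acid-induced ionisation of the new o-hydroxybenzyl ether returns the same methyl ether.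

Step 8
Reactants: 17 (S)-4-methyldihydrofuran-2(3H)-one
Product: 18 (4S)-2,4-dimethyltetrahydrofuran-2-ol
Conditions: MeLi (1.05 equiv), Et2O, −78 °C; AcOH, −78 °C
Reagents that add atoms: methyllithium, [Li]C
Why: Mono-addition of an organolithium to a γ-lactone stops at the lithium hemiketal alkoxide at low temperature and gives the lactol (in equilibrium with the open hydroxy ketone). The stereocentre is β to the carbonyl and not enolisable.

Step 9
Reactants: 18 (4S)-2,4-dimethyltetrahydrofuran-2-ol
Product: 19 (3S)-3,5-dimethyl-2,3-dihydrofuran
Conditions: cat. H3PO4, neat, 130–150 °C bath, product distilled as formed; dried over K2CO3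
Reagents that add atoms: none
Why: Acid-catalysed cyclodehydration of a γ-hydroxy ketone/lactol to the endocyclic enol ether, the way simple 5-methyl-2,3-dihydrofurans are made; distillation takes the product away from the acid. Proton loss and gain occur at C4 and the exocyclic methyl, never at C3, so the (S)-centre is kept.

Step 10
Reactants: 16 (3R)-12,14-dihydroxy-11-(methoxymethyl)-3-methyl-3,4,5,6,7,8,9,10-octahydro-1H-2-benzoxacyclododecin-1-one; 19 (3S)-3,5-dimethyl-2,3-dihydrofuran
Product: 21 O-demethyl-lasiodiplactone A (22 with OH in place of OCH3), via o-quinone methide 20 (not isolated)
Conditions: 19 (5–8 equiv), toluene, 4 Å MS, 160 °C, sealed tube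
Reagents that add atoms: none
Why: On heating, the o-hydroxybenzyl methyl ether loses methanol by 1,4-elimination to give o-quinone methide 20, which the enol ether 19 traps in an inverse-demand hetero-Diels–Alder reaction: the methylene carbon bonds to the nucleophilic C4 of 19 and the carbonyl oxygen to C5. Suprafacial addition across the ring alkene makes the pyran/tetrahydrofuran fusion cis, and approach to the face of 19 opposite its C3 methyl sets the ring-fusion CH (S) and the ketal carbon (S) relative to the existing (S)-centre; the remote (R)-carbinol plays no part.

Step 11
Reactants: 21 O-demethyl-lasiodiplactone A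
Product: 22 lasiodiplactone A
Conditions: MeI, K2CO3, acetone, reflux
Reagents that add atoms: iodomethane, CI
Why: Williamson O-methylation of the only remaining phenol; the hydrogen-bonded ortho-hydroxyl needs heating but has no competitor. Ketal and hindered lactone are stable to carbonate.

## Compound list

1 | oct-1-yne | C#CCCCCCC | starting material
2 | (R)-propylene oxide, (2R)-2-methyloxirane | C[C@@H]1CO1 | starting material
3 | lithium oct-1-yn-1-ide (not isolated) | [Li]C#CCCCCCC | intermediate
4 | (R)-undec-4-yn-2-ol | C[C@@H](O)CC#CCCCCCC | intermediate
5 | (R)-undec-10-yn-2-ol | C[C@@H](O)CCCCCCCC#C | intermediate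
6 | dilithium salt of 5 at oxygen and at the alkyne terminus (not isolated) | C[C@@H](O[Li])CCCCCCCC#C[Li] | intermediate
7 | (R)-11-hydroxydodec-2-ynoic acid | C[C@@H](O)CCCCCCCC#CC(=O)O | intermediate
8 | mixed anhydride of 7 with 2,4,6-trichlorobenzoic acid (not isolated) | C[C@@H](O)CCCCCCCC#CC(=O)OC(=O)c1c(Cl)cc(Cl)cc1Cl | intermediate
9 | (12R)-12-methyl-1-oxacyclododec-3-yn-2-one | C[C@@H]1CCCCCCCC#CC(=O)O1 | intermediate
10 | methyl 5-methoxy-3-oxopentanoate | COCCC(=O)CC(=O)OC | starting material
11 | methyl (2Z)-5-methoxy-3-(trimethylsilyloxy)pent-2-enoate | COCC/C(O[Si](C)(C)C)=C/C(=O)OC | intermediate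
12 | lithium dienolate of 11, lithium on the ester oxygen (not isolated) | CO/C(O[Li])=C/C(O[Si](C)(C)C)=C/COC | intermediate
13 | (1Z,3Z)-1,5-dimethoxy-1,3-bis(trimethylsilyloxy)penta-1,3-diene | CO/C(O[Si](C)(C)C)=C/C(O[Si](C)(C)C)=C/COC | intermediate
14 | cyclohexa-1,4-diene cycloadduct fused to the 12-membered lactone: C(OMe)(OSiMe3) next to the ester-bearing carbon, CH=C(OSiMe3), CH(CH2OMe) next to the chain-bearing carbon; diastereomer mixture (not isolated) | COCC1C(O[Si](C)(C)C)=CC(OC)(O[Si](C)(C)C)C2=C1CCCCCCC[C@@H](C)OC2=O | intermediate
15 | 12,14-bis(trimethylsilyl) ether of 16 (not isolated) | COCc1c(O[Si](C)(C)C)cc(O[Si](C)(C)C)c2c1CCCCCCC[C@@H](C)OC2=O | intermediate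
16 | (3R)-12,14-dihydroxy-11-(methoxymethyl)-3-methyl-3,4,5,6,7,8,9,10-octahydro-1H-2-benzoxacyclododecin-1-one | Oc1cc(O)c(COC)c2c1C(=O)O[C@H](C)CCCCCCC2 | intermediate
17 | (S)-4-methyldihydrofuran-2(3H)-one | O=C1C[C@H](C)CO1 | starting material
18 | (4S)-2,4-dimethyltetrahydrofuran-2-ol, anomeric mixture | CC1(O)C[C@H](C)CO1 | intermediate
19 | (3S)-3,5-dimethyl-2,3-dihydrofuran | CC1=C[C@H](C)CO1 | intermediate
20 | o-quinone methide from 16: C11 exocyclic methylidene, C12 carbonyl, C14 hydroxyl retained, (R)-lactone intact (not isolated) | C=C1C(=O)C=C(O)C2=C1CCCCCCC[C@@H](C)OC2=O | intermediate
21 | O-demethyl-lasiodiplactone A: free phenol ortho to the lactone carbonyl; cis-fused chromane ketal/tetrahydrofuran with (S)-ketal carbon, (S)-ring-fusion CH, (S)-CHCH3; (R)-lactone carbinol | Oc1cc2c(c3c1C(=O)O[C@H](C)CCCCCCC3)C[C@H]1[C@H](C)CO[C@@]1(C)O2 | intermediate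
22 | lasiodiplactone A: methyl ether of 21, same four stereocentres | COc1cc2c(c3c1C(=O)O[C@H](C)CCCCCCC3)C[C@H]1[C@H](C)CO[C@@]1(C)O2 | target

## Step count and least certain steps

Total: 11 steps. Longest linear sequence: 7 steps (1, 2, 3, 4, 7, 10, 11).

**Step 7 (key step).**
- What may go wrong: the cycloaddition joins two substituted termini (the CH2OMe-bearing diene carbon and the alkyl-bearing β-carbon of a non-activated ynoate). It may therefore be slower than thermal decay of 13 (silyl migration, hydrolysis, oligomerisation) or than propargyl-to-allenyl isomerisation of 9 on prolonged heating. Bond formation through C2 of the diene, leading to open-chain adducts, is a lesser risk.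
- Fallback: the cycloaddition is moved to a cheap acyclic ynoate that can be used in excess, and the macrocycle is closed afterwards by olefin metathesis. It sets out from 2 and 13 and comes back to the route at 16.
  - Opening of 2 with but-3-enylmagnesium bromide (cat. CuI, THF, −30 °C) gives (R)-hept-6-en-2-ol F1.
  - Carboxylation of hex-1-en-5-yne (n-BuLi, CO2) gives hept-6-en-2-ynoic acid F2.
  - Esterification (dicyclohexylcarbodiimide, cat. 4-(dimethylamino)pyridine, CH2Cl2, 0 °C) gives (R)-hept-6-en-2-yl hept-6-en-2-ynoate F3, again before any hindered benzoate exists.
  - Heating 13 in an excess of F3 at 130–140 °C, then acidic methanol, should give (R)-hept-6-en-2-yl 2-(but-3-en-1-yl)-4,6-dihydroxy-3-(methoxymethyl)benzoate F4.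
  - Ring-closing metathesis (second-generation Grubbs catalyst, CH2Cl2, 40 °C, high dilution) gives the 12-membered 7,8-alkene (3R)-12,14-dihydroxy-11-(methoxymethyl)-3-methyl-3,4,5,6,9,10-hexahydro-1H-2-benzoxacyclododecin-1-one F5 as an E/Z mixture.
  - Homogeneous hydrogenation (H2, RhCl(PPh3)3, benzene/EtOH), which spares the benzylic ether, gives 16.

**Step 4.**
- What may go wrong: oligomerisation (diolide and higher) may outrun closure of a 12-membered ring that contains a rigid four-atom linear unit. The activated ynoyl group may also suffer conjugate addition of the pyridine catalyst or of chloride.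
- Fallback: the ring is closed at the alkyl C–O bond instead of the acyl C–O bond, by Mitsunobu macrolactonisation with inversion in the enantiomeric series. It sets out from 1 and comes back at 9.
  - Steps 1–3 are repeated with commercial (S)-propylene oxide, giving (S)-undec-4-yn-2-ol F6, (S)-undec-10-yn-2-ol F7 and (S)-11-hydroxydodec-2-ynoic acid F8.
  - Slow addition of F8 to PPh3 and diisopropyl azodicarboxylate in toluene (0 °C → rt, high dilution) activates the alcohol, and the acidic ynoic carboxylate displaces it with inversion to give (R)-configured 9. No electrophilic ynoyl species is formed.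

**Step 10.**
- What may go wrong: thermal loss of methanol may need temperatures at which 19 is consumed faster by phenol- or methanol-addition and oligomerisation than by cycloaddition. The quinone methide (which can tautomerise to the para-quinone methide through the C14 hydroxyl) may self-condense, and facial selectivity on 19 may erode at 160 °C.
- Fallback: the pyran ring is built stepwise without a quinone methide. It sets out from 16 and 17 and returns at 21.
  - Pivaloylation of both phenols (PivCl, Et3N, 4-(dimethylamino)pyridine) gives the 12,14-bis-O-pivaloyl derivative F9.
  - BBr3 (CH2Cl2, −78 °C) converts the benzylic methyl ether into the 11-(bromomethyl) compound F10.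
  - The lithium enolate of 17 (LiN(SiMe3)2, THF, −78 °C) is alkylated by F10 anti to the β-methyl group, giving the trans-(3S,4S)-3-(arylmethyl)-4-methyl-γ-butyrolactone F11.
  - NaOMe in MeOH removes the pivalates to give the diphenol lactone F12; trans is the thermodynamic arrangement, so nothing is lost by epimerisation.
  - MeLi (3.3 equiv, THF, −78 °C; AcOH quench) converts the γ-lactone into its methyl lactol, and pyridinium p-toluenesulfonate in CH2Cl2 closes the thermodynamically favoured cis-fused ketal onto the C12 phenol, giving 21.

**Step 6.**
- What may go wrong: the lithium dienolate 12 carries a methoxy group β to its carbanionic terminus and may lose methoxide (E1cB) to a vinyl ketone derivative before it is silylated.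
- Fallback: the carbanion route is given up. Keto ester 10 is silylated twice in one pot by soft enolisation (TMSOTf, 2.2 equiv, Et3N, Et2O, 0 °C), in which an amine deprotonates O-silylated carbonyl cations and no metal dienolate exists at any time. It sets out from 10, bypasses 11 and 12, and returns at 13; it makes no new compound (F0).

## Further compounds

F1 | step 7 | (R)-hept-6-en-2-ol | C[C@@H](O)CCCC=C
F2 | step 7 | hept-6-en-2-ynoic acid | C=CCCC#CC(=O)O
F3 | step 7 | (R)-hept-6-en-2-yl hept-6-en-2-ynoate | C=CCCC#CC(=O)O[C@H](C)CCCC=C
F4 | step 7 | (R)-hept-6-en-2-yl 2-(but-3-en-1-yl)-4,6-dihydroxy-3-(methoxymethyl)benzoate | COCc1c(O)cc(O)c(C(=O)O[C@H](C)CCCC=C)c1CCC=C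
F5 | step 7 | (3R)-12,14-dihydroxy-11-(methoxymethyl)-3-methyl-3,4,5,6,9,10-hexahydro-1H-2-benzoxacyclododecin-1-one, E/Z mixture at C7=C8 | COCc1c(O)cc(O)c2c1CCC=CCCC[C@@H](C)OC2=O
F6 | step 4 | (S)-undec-4-yn-2-ol | C[C@H](O)CC#CCCCCCC
F7 | step 4 | (S)-undec-10-yn-2-ol | C[C@H](O)CCCCCCCC#C
F8 | step 4 | (S)-11-hydroxydodec-2-ynoic acid | C[C@H](O)CCCCCCCC#CC(=O)O
F9 | step 10 | 12,14-bis-O-pivaloyl derivative of 16 | CC(C)(C)C(=O)Oc1cc(OC(=O)C(C)(C)C)c(COC)c2c1C(=O)O[C@H](C)CCCCCCC2
F10 | step 10 | 11-(bromomethyl) analogue of F9 | CC(C)(C)C(=O)Oc1cc(OC(=O)C(C)(C)C)c(CBr)c2c1C(=O)O[C@H](C)CCCCCCC2
F11 | step 10 | (3S,4S)-4-methyl-3-(arylmethyl)dihydrofuran-2(3H)-one, aryl = 12,14-bis-O-pivaloyl macrolactone core attached through C11 | CC(C)(C)C(=O)Oc1cc(OC(=O)C(C)(C)C)c(C[C@H]2[C@H](C)COC2=O)c2c1C(=O)O[C@H](C)CCCCCCC2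
F12 | step 10 | diphenol obtained from F11 by removal of both pivalates | Oc1cc(O)c(C[C@H]2[C@H](C)COC2=O)c2c1C(=O)O[C@H](C)CCCCCCC2
F0 | step 6 | none | none
A1 | alternative 1 | 13-membered benzylic sulfone: lasiodiplactone A skeleton with ArCH2–SO2–CH2 in place of the ArCH2–CH2 bond of the macrocycle | COc1cc2c(c3c1C(=O)O[C@H](C)CCCCCCS(=O)(=O)C3)C[C@H]1[C@H](C)CO[C@@]1(C)O2
A2 | alternative 1 | lasiodiplactone A with a benzylic C=C bond in the macrocycle, E/Z mixture | COc1cc2c(c3c1C(=O)O[C@H](C)CCCCCC=C3)C[C@H]1[C@H](C)CO[C@@]1(C)O2
A3 | alternative 2 | (2S)-2-(arylmethyl)-3-methylbutanoic acid, aryl = 14-O-methyl-12-O-pivaloyl macrolactone core attached through C11 | COc1cc(OC(=O)C(C)(C)C)c(C[C@@H](C(C)C)C(=O)O)c2c1C(=O)O[C@H](C)CCCCCCC2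
A4 | alternative 2 | trans-(3S,4S)-α-(arylmethyl)-β-methyl-γ-butyrolactone with the same aryl group as A3 | COc1cc(OC(=O)C(C)(C)C)c(C[C@H]2[C@H](C)COC2=O)c2c1C(=O)O[C@H](C)CCCCCCC2
A5 | alternative 3 | 6-[(11R)-11-hydroxy-2,4-dioxododecyl]-2,2-dimethyl-4H-1,3-dioxin-4-one | CC1(C)OC(=O)C=C(CC(=O)CC(=O)CCCCCCC[C@@H](C)O)O1
A6 | alternative 3 | de-O-methyllasiodiplodin | Oc1cc(O)cc2c1C(=O)O[C@H](C)CCCCCCC2
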